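**Retrosynthetic overview**

1. Verbenachalcone ⇐ its penta-MOM ether, by a single acidic global deprotection.
2. Both aryl–CH2 bonds are cut at once: the bond from ring B (the hydroxyl-bearing ring, carbon para to its OH) to its benzylic CH2, and the twin bond on ring A (the methoxy ring, carbon para to the ether oxygen). This leads back to a dibromo diaryl ether and two molecules of 1-[2,4-bis(methoxymethoxy)phenyl]prop-2-en-1-ol; forward, a two-fold Heck arylation/redox isomerization joins three components in one flask.
3. Enabling feature: rings A and B each carry, on a carbon flanked by two ring CH groups, the same chain aryl C–CH2–CH2–C(=O)–(2,4-dioxygenated phenyl). This Ar–CH2–CH2–C=O array is exactly what Heck arylation of a secondary allylic alcohol delivers, so one carbinol serves both rings and carries the ketone at the alcohol oxidation level.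
4. Dibromo diaryl ether ⇐ SNAr of 4-bromo-2-methoxyphenol on 4-bromo-2-fluorobenzaldehyde, Baeyer–Villiger (CHO → OH), MOM protection. Carbinol ⇐ 2,4-dihydroxybenzaldehyde by MOM protection and vinyl Grignard addition.
5. No ring is formed in the route: all four benzene rings are bought. The ether-linked pair A–B is assembled first (step 1) and the two resorcinol rings are attached last (step 6).

Key step: step 6

Remark: the target has no stereocentre. The allylic alcohol building block is made and used as the racemate, and its only stereocentre becomes a ketone carbon in the key step.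

**Route**

Step 1
Reactants: 1 4-bromo-2-methoxyphenol; 2 4-bromo-2-fluorobenzaldehyde
Product: 3 4-bromo-2-(4-bromo-2-methoxyphenoxy)benzaldehyde
Conditions: K2CO3, DMF, 90 °C
Reagents that add atoms: none
Why: Nucleophilic aromatic substitution (SNAr): the fluoride ortho to the formyl group is activated for addition–elimination by the phenoxide of 1 and should be displaced far faster than the para bromide, so both C–Br bonds should survive.

Step 2
Reactants: 3 4-bromo-2-(4-bromo-2-methoxyphenoxy)benzaldehyde
Product: 5 4-bromo-2-(4-bromo-2-methoxyphenoxy)phenol, via aryl formate 4 (not isolated)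
Conditions: mCPBA, CH2Cl2, 0 °C → rt; then K2CO3 (cat.), MeOH, rt
Reagents that add atoms: mCPBA (3-chloroperbenzoic acid), O=C(OO)c1cccc(Cl)c1
Why: Baeyer–Villiger (Dakin-type) oxidation: the ortho-aryloxy donor should make the aryl ring the migrating group in the Criegee intermediate so that formate 4 forms, and mild methanolysis should free the phenol without touching the C–Br bonds or the methyl ether.

Step 3
Reactants: 5 4-bromo-2-(4-bromo-2-methoxyphenoxy)phenol
Product: 6 4-bromo-2-(4-bromo-2-methoxyphenoxy)-1-(methoxymethoxy)benzene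
Conditions: MOMCl, i-Pr2NEt, CH2Cl2, 0 °C → rt
Reagents that add atoms: chloromethyl methyl ether (MOMCl), COCCl
Why: O-Alkylation of the phenol (MOM acetal formation) masks the acidic OH, which as a phenoxide would deactivate the ring B bromide toward oxidative addition; the same acid-labile group is used on all phenols so that one final step removes them.

Step 4
Reactants: 7 2,4-dihydroxybenzaldehyde
Product: 8 2,4-bis(methoxymethoxy)benzaldehyde
Conditions: MOMCl (3 equiv), K2CO3, acetone, reflux
Reagents that add atoms: chloromethyl methyl ether (MOMCl), COCCl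
Why: Two-fold Williamson-type O-alkylation; carbonate in refluxing acetone should also alkylate the hydrogen-bonded ortho hydroxyl.

Step 5
Reactants: 8 2,4-bis(methoxymethoxy)benzaldehyde
Product: 9 rac-1-[2,4-bis(methoxymethoxy)phenyl]prop-2-en-1-ol
Conditions: CH2=CHMgBr, THF, −78 → 0 °C; sat. aq NH4Cl, cold
Reagents that add atoms: vinylmagnesium bromide, C=C[Mg]Br
Why: Grignard 1,2-addition to the aldehyde; the carbinol centre is formed racemic on purpose (it is erased in step 6), and the electron-rich allylic benzylic alcohol is kept away from acid and used without long storage.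

Step 6
Reactants: 6 4-bromo-2-(4-bromo-2-methoxyphenoxy)-1-(methoxymethoxy)benzene; 9 rac-1-[2,4-bis(methoxymethoxy)phenyl]prop-2-en-1-ol (2.6 equiv)
Product: 11 penta-O-MOM verbenachalcone, via ring-B bromo monoketone 10 (not isolated)
Conditions: Pd(OAc)2 (10 mol %), n-Bu4NBr (2 equiv), NaHCO3 (5 equiv), DMF, 100 °C
Reagents that add atoms: none
Why: Each cycle is a Heck arylation with redox relay: Pd(0) inserts into a C–Br bond, the aryl–Pd adds syn across the terminal alkene of 9 with the aryl group delivered to the CH2 terminus, β-hydride elimination of the carbinol C–H gives a Pd-bound enol that tautomerizes to the aryl ketone, and NaHCO3 takes up HBr. The ring A bromide (para to the weaker aryloxy donor) should react first to give 10, and the second cycle at the ring B bromide (para to OMOM) then forms the ring B aryl–CH2 bond, so that one flask joins three building blocks, makes both Ar–CH2 bonds and both carbonyl groups and delivers the complete C31 skeleton at the correct oxidation level. The closest known reaction type is the Heck (Jeffery-type) arylation of secondary allylic alcohols to β-aryl ketones, and multiple Heck couplings on dihaloarenes are standard. No ring is closed and no stereocentre is created; the carbinol centre of racemic 9 is erased. The step needs terminal regioselectivity in the insertion, secured by the monosubstituted alkene and the halide-bound neutral Pd pathway, and β-hydride elimination toward the carbinol carbon, favoured by the weak hydridic C–H bond next to oxygen, with any styrenyl alcohol isomer expected to be returned to the ketone by Pd–H re-addition and chain walking. Complete double coupling is secured by the excess of 9 and by both C–Br bonds being unhindered, each flanked by two ring CH groups.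

Step 7
Reactants: 11 penta-O-MOM verbenachalcone
Product: 12 verbenachalcone
Conditions: 3 M aq HCl, MeOH/THF, 50 °C
Reagents that add atoms: none
Why: Acid-catalysed cleavage of the five MOM acetals by transacetalization to methanol; the aryl methyl ether, the diaryl ether and the ketones should be inert to dilute HCl at this temperature, and methanol traps the formaldehyde unit as its dimethyl acetal.

**Compound list**

1 | 4-bromo-2-methoxyphenol | COc1cc(Br)ccc1O | starting material
2 | 4-bromo-2-fluorobenzaldehyde | O=Cc1ccc(Br)cc1F | starting material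
3 | 4-bromo-2-(4-bromo-2-methoxyphenoxy)benzaldehyde | COc1cc(Br)ccc1Oc1cc(Br)ccc1C=O | intermediate
4 | 4-bromo-2-(4-bromo-2-methoxyphenoxy)phenyl formate (not isolated) | COc1cc(Br)ccc1Oc1cc(Br)ccc1OC=O | intermediate
5 | 4-bromo-2-(4-bromo-2-methoxyphenoxy)phenol | COc1cc(Br)ccc1Oc1cc(Br)ccc1O | intermediate
6 | 4-bromo-2-(4-bromo-2-methoxyphenoxy)-1-(methoxymethoxy)benzene | COCOc1ccc(Br)cc1Oc1ccc(Br)cc1OC | intermediate
7 | 2,4-dihydroxybenzaldehyde | O=Cc1ccc(O)cc1O | starting material
8 | 2,4-bis(methoxymethoxy)benzaldehyde | COCOc1ccc(C=O)c(OCOC)c1 | intermediate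
9 | rac-1-[2,4-bis(methoxymethoxy)phenyl]prop-2-en-1-ol | C=CC(O)c1ccc(OCOC)cc1OCOC | intermediate
10 | 1-[2,4-bis(methoxymethoxy)phenyl]-3-{4-[5-bromo-2-(methoxymethoxy)phenoxy]-3-methoxyphenyl}propan-1-one (not isolated) | COCOc1ccc(C(=O)CCc2ccc(Oc3cc(Br)ccc3OCOC)c(OC)c2)c(OCOC)c1 | intermediate
11 | penta-O-MOM verbenachalcone: 1-[2,4-bis(methoxymethoxy)phenyl]-3-[4-(5-{3-[2,4-bis(methoxymethoxy)phenyl]-3-oxopropyl}-2-(methoxymethoxy)phenoxy)-3-methoxyphenyl]propan-1-one | COCOc1ccc(C(=O)CCc2ccc(Oc3cc(CCC(=O)c4ccc(OCOC)cc4OCOC)ccc3OCOC)c(OC)c2)c(OCOC)c1 | intermediate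
12 | verbenachalcone: 1-(2,4-dihydroxyphenyl)-3-[4-(5-[3-(2,4-dihydroxyphenyl)-3-oxopropyl]-2-hydroxyphenoxy)-3-methoxyphenyl]propan-1-one | COc1cc(CCC(=O)c2ccc(O)cc2O)ccc1Oc1cc(CCC(=O)c2ccc(O)cc2O)ccc1O | target

**Step count and risks**

Total steps: 7. Longest linear sequence: 5 (steps 1, 2, 3, 6, 7); steps 4 and 5 form the second branch.

Steps most likely to fail:

Step 6. The two-fold coupling may stall after the first cycle because oxidative addition into the electron-rich ring B C–Br bond is slow. β-Hydride elimination may also go toward the benzylic CH2, and Pd–H may isomerize the carbinol to a saturated ketone and so consume it. Fallback with reversed polarity, setting out from 6 and 9 and returning at 11: a two-fold Miyaura borylation of 6 (B2pin2, PdCl2(dppf), KOAc, dioxane, 90 °C) should give 2,2'-{[4-(methoxymethoxy)-1,3-phenylene... ] } in short the bis(pinacolboronate) of the diaryl ether F1. Oxidation of 9 with MnO2 (CH2Cl2, rt) should give 1-[2,4-bis(methoxymethoxy)phenyl]prop-2-en-1-one F2, used at once. A rhodium-catalysed conjugate addition of F1 to an excess of F2 ([Rh(cod)Cl]2, KOH, dioxane/H2O, 50 °C, Hayashi–Miyaura type) should then form the same two aryl–CH2 bonds and give 11.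

Step 2. Hydride migration may compete with aryl migration in the Criegee intermediate and give the carboxylic acid, or the bromine-deactivated aldehyde may be oxidized too slowly. Fallback setting out from 1 and returning at 5: SNAr of 1 on 4-bromo-2-fluoro-1-nitrobenzene (K2CO3, DMF, 50 °C) should give 4-bromo-2-(4-bromo-2-methoxyphenoxy)-1-nitrobenzene F3. Reduction with Fe, NH4Cl in EtOH/H2O at 70 °C should give 4-bromo-2-(4-bromo-2-methoxyphenoxy)aniline F4 with the C–Br bonds intact. Diazotization (NaNO2, aq H2SO4, 0 °C) should give 4-bromo-2-(4-bromo-2-methoxyphenoxy)benzenediazonium hydrogensulfate F5, and its hydrolysis (Cu2O, Cu(NO3)2, H2O, rt) should give phenol 5.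

Step 7. Cleavage of the less labile para-MOM ethers may remain incomplete, or the freed electron-rich resorcinol rings may capture the liberated formaldehyde equivalent under acid (methylene bridging). Fallback with hydrogenolysable protection, setting out from 5 and 7 and returning at 12:
- Benzylation of 5 (BnBr, K2CO3, DMF) should give 1-(benzyloxy)-4-bromo-2-(4-bromo-2-methoxyphenoxy)benzene F6.
- Benzylation of 7 (BnBr, K2CO3, DMF, 60 °C) should give 2,4-bis(benzyloxy)benzaldehyde F7.
- Vinylmagnesium bromide addition should give rac-1-[2,4-bis(benzyloxy)phenyl]prop-2-en-1-ol F8.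
- The two-fold Heck reaction under the conditions of step 6 should pass through 1-[2,4-bis(benzyloxy)phenyl]-3-{4-[2-(benzyloxy)-5-bromophenoxy]-3-methoxyphenyl}propan-1-one F9 and give penta-O-benzyl verbenachalcone F10.
- Hydrogenolysis (H2 1 atm, Pd/C, EtOAc/THF, rt, stopped at full debenzylation) should give 12 under neutral conditions.

**Further compounds**

F1 | step 6 | 2,2'-bis(pinacolboronate) analogue of 6: 2-{4-(methoxymethoxy)-3-[2-methoxy-4-(4,4,5,5-tetramethyl-1,3,2-dioxaborolan-2-yl)phenoxy]phenyl}-4,4,5,5-tetramethyl-1,3,2-dioxaborolane | COCOc1ccc(B2OC(C)(C)C(C)(C)O2)cc1Oc1ccc(B2OC(C)(C)C(C)(C)O2)cc1OC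
F2 | step 6 | 1-[2,4-bis(methoxymethoxy)phenyl]prop-2-en-1-one | C=CC(=O)c1ccc(OCOC)cc1OCOC
F3 | step 2 | 4-bromo-2-(4-bromo-2-methoxyphenoxy)-1-nitrobenzene | COc1cc(Br)ccc1Oc1cc(Br)ccc1[N+](=O)[O-]
F4 | step 2 | 4-bromo-2-(4-bromo-2-methoxyphenoxy)aniline | COc1cc(Br)ccc1Oc1cc(Br)ccc1N
F5 | step 2 | 4-bromo-2-(4-bromo-2-methoxyphenoxy)benzenediazonium hydrogensulfate | COc1cc(Br)ccc1Oc1cc(Br)ccc1[N+]#N.OS(=O)(=O)[O-]
F6 | step 7 | 1-(benzyloxy)-4-bromo-2-(4-bromo-2-methoxyphenoxy)benzene | COc1cc(Br)ccc1Oc1cc(Br)ccc1OCc1ccccc1
F7 | step 7 | 2,4-bis(benzyloxy)benzaldehyde | O=Cc1ccc(OCc2ccccc2)cc1OCc1ccccc1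
F8 | step 7 | rac-1-[2,4-bis(benzyloxy)phenyl]prop-2-en-1-ol | C=CC(O)c1ccc(OCc2ccccc2)cc1OCc1ccccc1
F9 | step 7 | 1-[2,4-bis(benzyloxy)phenyl]-3-{4-[2-(benzyloxy)-5-bromophenoxy]-3-methoxyphenyl}propan-1-one | COc1cc(CCC(=O)c2ccc(OCc3ccccc3)cc2OCc2ccccc2)ccc1Oc1cc(Br)ccc1OCc1ccccc1
F10 | step 7 | penta-O-benzyl verbenachalcone | COc1cc(CCC(=O)c2ccc(OCc3ccccc3)cc2OCc2ccccc2)ccc1Oc1cc(CCC(=O)c2ccc(OCc3ccccc3)cc2OCc2ccccc2)ccc1OCc1ccccc1
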